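**Retrosynthetic overview**
- The strategy rests on ring B, a benzoic acid whose C1 (CO2H) and C6 (pentyl) are adjacent and whose oxygens sit at C2 and C4, meta to each other. C1/C6 map onto the two alkyne carbons of an oct-2-ynoate, and C2–C5 onto a 1,1,3-trioxygenated butadiene.
- Last disconnections: hydrogenolysis of two benzyl groups, then the depside ester C–O bond between O-4 of ring B and the carbonyl carbon of ring A.
- Ring A is not built. It comes from 5-propylresorcinol by formylation, 4-O-methylation, 2-O-benzylation and oxidation to the acid.
- Ring B is the only ring formed. A [4+2] cycloaddition of the bis(silyloxy)diene from methyl acetoacetate with benzyl oct-2-ynoate makes C1–C2 and C5–C6, and loss of methanol plus desilylation gives the arene.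
- Order: ynoate and diene, then ring B (key step), then ring A acid, esterification, and debenzylation.

Key step: step 4

Assumption: the silyl enol ether and the diene derived from methyl acetoacetate are drawn as single double-bond isomers; either geometry would serve, because that geometry disappears when ring B aromatises.

**Step 1**
Reactants: 1 hept-1-yne; 2 benzyl chloroformate
Product: 4 benzyl oct-2-ynoate, via heptynyllithium 3 (not isolated)
Conditions: n-BuLi, THF, −78 °C; then transfer into 2 (slight excess), THF, −78 °C to rt
Reagents that add atoms: none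
Why: Deprotonation of the terminal alkyne gives acetylide 3, which undergoes acyl substitution on the chloroformate (alkynyllithium acylation), and inverse addition at low temperature keeps the product ynoate from meeting excess acetylide.

**Step 2**
Reactants: 5 methyl acetoacetate
Product: 6 methyl (2E)-3-(trimethylsilyloxy)but-2-enoate
Conditions: Me3SiCl, Et3N, hexane, rt; filter, distil
Reagents that add atoms: chlorotrimethylsilane, C[Si](C)(C)Cl
Why: Soft enolisation of the β-keto ester by Et3N followed by O-silylation is the standard route to the silyl enol ether of an acetoacetate.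

**Step 3**
Reactants: 6 methyl (2E)-3-(trimethylsilyloxy)but-2-enoate
Product: 8 (1Z)-1-methoxy-1,3-bis(trimethylsilyloxy)buta-1,3-diene, via lithium dienolate 7 (not isolated)
Conditions: LiN(i-Pr)2 (LDA, commercial solution), THF, −78 °C; then Me3SiCl, −78 to 0 °C; pentane, filter under argon, distil in vacuo, use fresh
Reagents that add atoms: chlorotrimethylsilane, C[Si](C)(C)Cl
Why: LDA removes a γ-proton of the vinylogous ester to give the extended dienolate 7, and the hard silicon electrophile traps it on oxygen to give the silyl ketene acetal diene (kinetic O-silylation of an ester dienolate).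

**Step 4**
Reactants: 8 (1Z)-1-methoxy-1,3-bis(trimethylsilyloxy)buta-1,3-diene; 4 benzyl oct-2-ynoate
Product: 11 benzyl 2,4-dihydroxy-6-pentylbenzoate, via cycloadduct 9 (not isolated), via bis(silyl ether) 10 (not isolated)
Conditions: PhMe (minimal), 120 °C, sealed tube, 8 in excess added in portions; then 1 M HCl, THF, rt
Reagents that add atoms: none
Why: The electron-rich silyl ketene acetal diene 8 and the electron-poor ynoate 4 should combine in a thermal, normal-demand and strongly asynchronous [4+2] cycloaddition, in which the bond from the diene CH2 terminus to the pentyl-bearing β-carbon of 4 forms ahead of the bond from the ketene acetal carbon to the ester-bearing α-carbon. The closest known reaction type is the Diels–Alder addition of 1-alkoxy-1,3-bis(silyloxy)butadienes and 1,1-dialkoxy-3-silyloxybutadienes to acetylenic esters, followed by aromatisation to resorcylates. Ring B closes as a six-membered carbocycle in this intermolecular [4+2] mode, four carbons from 8 and two from 4, giving cyclohexa-1,4-diene 9. No stereocentre needs control, because the ketal carbon of 9 is racemic and becomes planar when 9 loses methanol by 1,4-elimination to the aryl bis(silyl ether) 10. The one selectivity required is regiochemical, and polarity matching secures it: the most nucleophilic diene carbon (CH2) pairs with the most electrophilic carbon of 4 (the β-carbon), which places pentyl next to the ester and the oxygens at C2 and C4. Dilute HCl then cleaves both aryl silyl ethers, leaving 11 with a free 4-hydroxyl and a 2-hydroxyl hydrogen-bonded to the benzyl ester.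

**Step 5**
Reactants: 12 5-propylbenzene-1,3-diol (divarinol)
Product: 14 2,4-dihydroxy-6-propylbenzaldehyde, via iminium chloride 13 (not isolated)
Conditions: POCl3, DMF, 0 °C to rt; then H2O, 50 °C
Reagents that add atoms: N,N-dimethylformamide, CN(C)C=O; water, O
Why: Vilsmeier–Haack formylation should attack the ring carbon para to one hydroxyl and ortho to the other (the orcinol-type position), and aqueous hydrolysis of aryl iminium salt 13 releases the aldehyde.

**Step 6**
Reactants: 14 2,4-dihydroxy-6-propylbenzaldehyde
Product: 15 2-hydroxy-4-methoxy-6-propylbenzaldehyde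
Conditions: MeI (one equivalent), K2CO3 (one equivalent), acetone, rt
Reagents that add atoms: iodomethane, CI
Why: In this Williamson etherification the 2-hydroxyl is held in a hydrogen bond to the formyl oxygen, so the more acidic and accessible 4-hydroxyl should be methylated first.

**Step 7**
Reactants: 15 2-hydroxy-4-methoxy-6-propylbenzaldehyde
Product: 16 2-benzyloxy-4-methoxy-6-propylbenzaldehyde
Conditions: BnBr, K2CO3, DMF, 60 °C
Reagents that add atoms: benzyl bromide, BrCc1ccccc1
Why: The remaining chelated phenol should undergo Williamson benzylation under these more forcing conditions, masking it as an ether that falls away in the final hydrogenolysis.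

**Step 8**
Reactants: 16 2-benzyloxy-4-methoxy-6-propylbenzaldehyde
Product: 17 2-benzyloxy-4-methoxy-6-propylbenzoic acid
Conditions: NaClO2, NaH2PO4, 2-methylbut-2-ene (large excess), t-BuOH/H2O, rt
Reagents that add atoms: sodium chlorite, [Na+].[O-]Cl=O
Why: Pinnick oxidation converts the hindered aryl aldehyde to the acid without touching the ethers, and the alkene scavenger removes hypochlorous acid before it can chlorinate the electron-rich ring.

**Step 9**
Reactants: 11 benzyl 2,4-dihydroxy-6-pentylbenzoate; 17 2-benzyloxy-4-methoxy-6-propylbenzoic acid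
Product: 19 benzyl 4-[(2-benzyloxy-4-methoxy-6-propylbenzoyl)oxy]-2-hydroxy-6-pentylbenzoate, via O-acylisourea 18 (not isolated)
Conditions: DCC, DMAP (cat.), CH2Cl2, 0 °C to rt
Reagents that add atoms: none
Why: In this Steglich-type esterification DCC activates 17 as O-acylisourea 18 and DMAP relays the acyl group to the free 4-hydroxyl of 11, while the 2-hydroxyl, hydrogen-bonded to and flanked by the benzyl ester, should stay unacylated.

**Step 10**
Reactants: 19 benzyl 4-[(2-benzyloxy-4-methoxy-6-propylbenzoyl)oxy]-2-hydroxy-6-pentylbenzoate
Product: 20 stenosporic acid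
Conditions: H2 (1 atm), 10% Pd/C, EtOAc, rt
Reagents that add atoms: none
Why: Catalytic hydrogenolysis should cleave the benzyl ester and the benzyl aryl ether together, while the depside aryl ester, the methyl ether and the alkyl chains are inert, and a non-nucleophilic solvent at rt avoids transesterification and decarboxylation.

**Compound list**
1 | hept-1-yne | CCCCCC#C | starting material
2 | benzyl chloroformate | O=C(Cl)OCc1ccccc1 | starting material
3 | hept-1-yn-1-yllithium | [Li]C#CCCCCC | intermediate (not isolated)
4 | benzyl oct-2-ynoate | CCCCCC#CC(=O)OCc1ccccc1 | intermediate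
5 | methyl acetoacetate | COC(=O)CC(C)=O | starting material
6 | methyl (2E)-3-(trimethylsilyloxy)but-2-enoate | COC(=O)/C=C(\C)O[Si](C)(C)C | intermediate
7 | lithium (1E)-1-methoxy-3-(trimethylsilyloxy)buta-1,3-dien-1-olate | CO/C([O-])=C/C(=C)O[Si](C)(C)C.[Li+] | intermediate (not isolated)
8 | (1Z)-1-methoxy-1,3-bis(trimethylsilyloxy)buta-1,3-diene | CO/C(O[Si](C)(C)C)=C/C(=C)O[Si](C)(C)C | intermediate
9 | benzyl 6-methoxy-2-pentyl-4,6-bis(trimethylsilyloxy)cyclohexa-1,4-diene-1-carboxylate (racemic) | CCCCCC1=C(C(=O)OCc2ccccc2)C(OC)(O[Si](C)(C)C)C=C(O[Si](C)(C)C)C1 | intermediate (not isolated)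
10 | benzyl 2-pentyl-4,6-bis(trimethylsilyloxy)benzoate | CCCCCc1cc(O[Si](C)(C)C)cc(O[Si](C)(C)C)c1C(=O)OCc1ccccc1 | intermediate (not isolated)
11 | benzyl 2,4-dihydroxy-6-pentylbenzoate | CCCCCc1cc(O)cc(O)c1C(=O)OCc1ccccc1 | intermediate
12 | 5-propylbenzene-1,3-diol (divarinol) | CCCc1cc(O)cc(O)c1 | starting material
13 | [(2,4-dihydroxy-6-propylphenyl)methylidene]dimethylammonium chloride | CCCc1cc(O)cc(O)c1C=[N+](C)C.[Cl-] | intermediate (not isolated)
14 | 2,4-dihydroxy-6-propylbenzaldehyde | CCCc1cc(O)cc(O)c1C=O | intermediate
15 | 2-hydroxy-4-methoxy-6-propylbenzaldehyde | CCCc1cc(OC)cc(O)c1C=O | intermediate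
16 | 2-benzyloxy-4-methoxy-6-propylbenzaldehyde | CCCc1cc(OC)cc(OCc2ccccc2)c1C=O | intermediate
17 | 2-benzyloxy-4-methoxy-6-propylbenzoic acid | CCCc1cc(OC)cc(OCc2ccccc2)c1C(=O)O | intermediate
18 | O-(2-benzyloxy-4-methoxy-6-propylbenzoyl)-N,N'-dicyclohexylisourea | CCCc1cc(OC)cc(OCc2ccccc2)c1C(=O)OC(=NC1CCCCC1)NC1CCCCC1 | intermediate (not isolated)
19 | benzyl 4-[(2-benzyloxy-4-methoxy-6-propylbenzoyl)oxy]-2-hydroxy-6-pentylbenzoate | CCCCCc1cc(OC(=O)c2c(OCc3ccccc3)cc(OC)cc2CCC)cc(O)c1C(=O)OCc1ccccc1 | intermediate
20 | stenosporic acid, 2-hydroxy-4-[(2-hydroxy-4-methoxy-6-propylbenzoyl)oxy]-6-pentylbenzoic acid | CCCCCc1cc(OC(=O)c2c(O)cc(OC)cc2CCC)cc(O)c1C(=O)O | target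

**Step count**
Total: 10 steps. Longest linear sequence: 6 steps (steps 5, 6, 7, 8, 9, 10, from divarinol 12).

**Steps most likely to fail**

Step 4. The cycloaddition of a β-alkyl ynoate may be slower than thermal decay of the diene (silyl migration, adventitious hydrolysis), so conversion may stall. The ketal carbon of the adduct may also shed trimethylsilanol instead of methanol, which would leave the 2-oxygen methylated. The fallback sets out from 4 and comes back at 10. Commercial dimedone is silylated (Me3SiCl, Et3N) to 5,5-dimethyl-3-(trimethylsilyloxy)cyclohex-2-en-1-one F1. Kinetic deprotonation at C6 with LiN(i-Pr)2 and trapping with Me3SiCl should give 5,5-dimethyl-1,3-bis(trimethylsilyloxy)cyclohexa-1,3-diene F2. This diene is locked s-cis and carries no alkoxy leaving group. Heating F2 with 4 without solvent at about 140 °C should give benzyl 8,8-dimethyl-3-pentyl-1,5-bis(trimethylsilyloxy)bicyclo[2.2.2]octa-2,5-diene-2-carboxylate F3, with the same regiochemical pairing (CH terminus to the β-carbon). Under the same heating F3 should extrude 2-methylpropene by retro-Diels–Alder reaction to give 10, and the HCl work-up of step 4 then delivers 11.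

Step 9. Acyl transfer from the O-acylisourea of a di-ortho-substituted acid may be slower than its O-to-N acyl migration to an N-acylurea, and forcing the reaction may begin to acylate the chelated 2-hydroxyl. The fallback sets out from 17 and comes back at 19. Acid 17 is converted with oxalyl chloride and catalytic DMF in CH2Cl2 into 2-benzyloxy-4-methoxy-6-propylbenzoyl chloride F4. F4 is then added to 11 and K2CO3 in acetone at 0 °C to rt, where only the more acidic 4-hydroxyl is ionised, so selectivity rests on phenoxide formation and no carbodiimide adduct is involved.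

Step 6. Alkylation may not stop at the 4-oxygen, and over-methylation of the chelated 2-hydroxyl would erode the differentiation of the two phenols. The fallback sets out from 14 and comes back at 15. Both hydroxyls are methylated on purpose (excess MeI, K2CO3, DMF) to give 2,4-dimethoxy-6-propylbenzaldehyde F5. BCl3 in CH2Cl2 at −78 to 0 °C should then cleave only the methyl ether ortho to the formyl group, through a boron chelate, to give 15.

**Further compounds**
F1 | step 4 | 5,5-dimethyl-3-(trimethylsilyloxy)cyclohex-2-en-1-one | CC1(C)CC(=O)C=C(O[Si](C)(C)C)C1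
F2 | step 4 | 5,5-dimethyl-1,3-bis(trimethylsilyloxy)cyclohexa-1,3-diene | CC1(C)CC(O[Si](C)(C)C)=CC(O[Si](C)(C)C)=C1
F3 | step 4 | benzyl 8,8-dimethyl-3-pentyl-1,5-bis(trimethylsilyloxy)bicyclo[2.2.2]octa-2,5-diene-2-carboxylate (racemic) | CCCCCC1=C(C(=O)OCc2ccccc2)C2(O[Si](C)(C)C)C=C(O[Si](C)(C)C)C1C(C)(C)C2
F4 | step 9 | 2-benzyloxy-4-methoxy-6-propylbenzoyl chloride | CCCc1cc(OC)cc(OCc2ccccc2)c1C(=O)Cl
F5 | step 6 | 2,4-dimethoxy-6-propylbenzaldehyde | CCCc1cc(OC)cc(OC)c1C=O
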